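**Strategy.** Ring B of the icetexane core (C5–C6–C7–C8–C9–C20–C10, icetexane numbering) is cut at C5–C6 and C9–C20. This is a (4+3) annulation of the allyl unit C5–C10–C20 of ring A with the aryl-ketone unit C6–C7–C8–C9. The 19,6-lactone serves as the tether: a phenacyl ester joins a ring-A Morita–Baylis–Hillman carbonate to the bromoarene. One zerovalent-palladium catalyst then performs a Tsuji–Trost alkylation (C6 to C5, closing the γ-lactone) and a 7-endo Mizoroki–Heck cyclisation (C9 to C20, closing ring B) in a single operation. The C4 quaternary centre comes from an asymmetric Diels–Alder reaction; two hydride reductions and oxidation of ring C finish the synthesis.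

Key step: step 10

Remark: the (R,R)-TADDOL in step 5 is assumed to induce the (S) quaternary centre; if it induces (R), its enantiomer is used.

**Step 1**
Reactants: 1 1,2,4-trimethoxybenzene; 2 acetone
Product: 3 2-(2,3,6-trimethoxyphenyl)propan-2-ol
Conditions: n-BuLi, THF, 0 °C; then acetone, −78 °C to 23 °C
Reagents that add atoms: none
Why: Directed ortho-lithiation should occur at the ring C–H flanked by two methoxy groups, and the aryllithium adds 1,2 to acetone.

**Step 2**
Reactants: 3 2-(2,3,6-trimethoxyphenyl)propan-2-ol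
Product: 4 1,2,4-trimethoxy-3-(propan-2-yl)benzene
Conditions: Et3SiH, CF3CO2H, CH2Cl2, 0 °C to 23 °C
Reagents that add atoms: none
Why: Ionic hydrogenation: the acid ionises the tertiary benzylic alcohol to a cation stabilised by two ortho methoxy groups and the silane delivers hydride.

**Step 3**
Reactants: 4 1,2,4-trimethoxy-3-(propan-2-yl)benzene; 5 chloroacetyl chloride
Product: 6 2-chloro-1-[2,4,5-trimethoxy-3-(propan-2-yl)phenyl]ethan-1-one
Conditions: SnCl4, CH2Cl2, −10 °C to 23 °C
Reagents that add atoms: none
Why: Friedel–Crafts acylation should go to the free position that is para to one methoxy group and ortho to another, the most electron-rich site of 4.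

**Step 4**
Reactants: 6 2-chloro-1-[2,4,5-trimethoxy-3-(propan-2-yl)phenyl]ethan-1-one
Product: 7 1-[2-bromo-3,4,6-trimethoxy-5-(propan-2-yl)phenyl]-2-chloroethan-1-one
Conditions: N-bromosuccinimide, MeCN, 0 °C to 23 °C, dark
Reagents that add atoms: N-bromosuccinimide, O=C1CCC(=O)N1Br
Why: Electrophilic aromatic bromination can only take the single free ring position (ortho to a methoxy group, para to the isopropyl group), and the polar, non-radical conditions favour the ring over the α-carbon of the ketone.

**Step 5**
Reactants: 8 (E)-3-(tert-butyldimethylsilyloxy)-N,N-dimethylbuta-1,3-dien-1-amine; 9 methacrolein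
Product: 11 (1S)-1-methyl-4-oxocyclohex-2-ene-1-carbaldehyde, via amino silyl enol ether cycloadduct 10 (not isolated)
Conditions: (R,R)-1-naphthyl-TADDOL (20 mol %), toluene, −78 °C; then aq. HF, MeCN, 0 °C
Reagents that add atoms: none
Why: Hydrogen-bond-catalysed enantioselective Diels–Alder reaction of an aminosiloxydiene with an α-substituted acrolein: the diol activates methacrolein and shields one of its faces, which sets the quaternary centre, and HF then cleaves the silyl enol ether and eliminates dimethylamine to unveil the enone.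

**Step 6**
Reactants: 11 (1S)-1-methyl-4-oxocyclohex-2-ene-1-carbaldehyde; 12 formaldehyde
Product: 13 (1S)-3-(hydroxymethyl)-1-methyl-4-oxocyclohex-2-ene-1-carbaldehyde
Conditions: aq. HCHO (37 %), DMAP (0.3 equiv), THF/H2O, 23 °C
Reagents that add atoms: none
Why: Morita–Baylis–Hillman reaction: DMAP adds to the enone β-carbon, the enolate is hydroxymethylated at the α-carbon and DMAP is expelled; the neopentyl aldehyde should not compete with formaldehyde.

**Step 7**
Reactants: 13 (1S)-3-(hydroxymethyl)-1-methyl-4-oxocyclohex-2-ene-1-carbaldehyde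
Product: 14 tert-butyl [(3S)-3-formyl-3-methyl-6-oxocyclohex-1-en-1-yl]methyl carbonate
Conditions: Boc2O, DMAP (5 mol %), CH2Cl2, 0 °C
Reagents that add atoms: di-tert-butyl dicarbonate, CC(C)(C)OC(=O)OC(=O)OC(C)(C)C
Why: DMAP-catalysed O-acylation of the primary allylic alcohol gives the allylic carbonate needed for ionisation by palladium.

**Step 8**
Reactants: 14 tert-butyl [(3S)-3-formyl-3-methyl-6-oxocyclohex-1-en-1-yl]methyl carbonate
Product: 15 (1S)-3-{[(tert-butoxycarbonyl)oxy]methyl}-1-methyl-4-oxocyclohex-2-ene-1-carboxylic acid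
Conditions: NaClO2, NaH2PO4, 2-methyl-2-butene, t-BuOH/H2O, 0 °C to 23 °C
Reagents that add atoms: sodium chlorite, [Na+].[O-]Cl=O
Why: Pinnick oxidation converts the aldehyde into the acid at pH 4 and should leave the enone and the allylic carbonate untouched.

**Step 9**
Reactants: 15 (1S)-3-{[(tert-butoxycarbonyl)oxy]methyl}-1-methyl-4-oxocyclohex-2-ene-1-carboxylic acid; 7 1-[2-bromo-3,4,6-trimethoxy-5-(propan-2-yl)phenyl]-2-chloroethan-1-one
Product: 16 2-[2-bromo-3,4,6-trimethoxy-5-(propan-2-yl)phenyl]-2-oxoethyl (1S)-3-{[(tert-butoxycarbonyl)oxy]methyl}-1-methyl-4-oxocyclohex-2-ene-1-carboxylate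
Conditions: KHCO3, NaI (10 mol %), DMF, 0 °C to 23 °C
Reagents that add atoms: none
Why: SN2 alkylation of the carboxylate by the phenacyl chloride (Finkelstein activation in the flask); bicarbonate is too weak to enolise the phenacyl ester, so the tethered substrate should be isolable.

**Step 10**
Reactants: 16 2-[2-bromo-3,4,6-trimethoxy-5-(propan-2-yl)phenyl]-2-oxoethyl (1S)-3-{[(tert-butoxycarbonyl)oxy]methyl}-1-methyl-4-oxocyclohex-2-ene-1-carboxylate
Product: 18 (4S,5R,6R)-11,12,14-trimethoxy-1,7-dioxo-9(10→20)-abeo-abieta-8,11,13,10(20)-tetraen-19,6-olide, via bicyclic exo-methylene lactone 17 (not isolated)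
Conditions: Pd2(dba)3 (5 mol %), P(t-Bu)3·HBF4 (20 mol %), Cy2NMe (3 equiv), 1,4-dioxane, 23 °C then 80 °C
Reagents that add atoms: none
Why: Zerovalent palladium ionises the allylic tert-butyl carbonate to a π-allyl complex with loss of CO2; the tert-butoxide set free deprotonates the phenacyl CH2 (C6) and the enolate attacks the ring terminus C5 (Tsuji–Trost alkylation), which leaves the exocyclic methylene C10=C20. Oxidative addition into the C9–Br bond then gives an arylpalladium species that inserts across this enone alkene with the aryl group going to the terminal β-carbon C20, and β-hydride elimination of a benzylic hydrogen gives the C10=C20 alkene conjugated with the arene and the C1 ketone (Mizoroki–Heck); the closest known reaction type is the palladium-catalysed domino Tsuji–Trost/Heck cyclisation. The γ-lactone closes in the 5-exo mode at the allyl terminus and ring B closes by a 7-endo-trig insertion. C5 is set by the ester tether, which can deliver C6 only to the face of the C4 carboxyl group (cis-fused lactone on ring A); C6 is set by the aroyl group taking the convex face of the bicyclic lactone, trans to C10, which should also be the more stable arrangement at this epimerisable centre, and the mild amine base limits later epimerisation. The step needs attack at C5 and not C20 of the allyl unit (five- against seven-membered lactone), 7-endo and not 6-exo insertion (enone polarisation, no quaternary C10, and the strain of a six-membered ring across the trans junction at C5–C6), and elimination toward C20 and not C5 (two benzylic hydrogens, conjugated product).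

**Step 11**
Reactants: 18 (4S,5R,6R)-11,12,14-trimethoxy-1,7-dioxo-9(10→20)-abeo-abieta-8,11,13,10(20)-tetraen-19,6-olide
Product: 19 (1R,4S,5R,6R)-1-hydroxy-11,12,14-trimethoxy-7-oxo-9(10→20)-abeo-abieta-8,11,13,10(20)-tetraen-19,6-olide
Conditions: NaBH4 (1.0 equiv), CeCl3·7H2O, MeOH/CH2Cl2, −78 °C
Reagents that add atoms: none
Why: Luche 1,2-reduction should take the enone carbonyl before the hindered, donor-deactivated aryl ketone, and the small hydride adds axially from the α face (only the axial hydrogens at C3 and C5 lie there) to give the equatorial 1β (1R) alcohol.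

**Step 12**
Reactants: 19 (1R,4S,5R,6R)-1-hydroxy-11,12,14-trimethoxy-7-oxo-9(10→20)-abeo-abieta-8,11,13,10(20)-tetraen-19,6-olide
Product: 20 (1R,4S,5R,6R,7S)-1,7-dihydroxy-11,12,14-trimethoxy-9(10→20)-abeo-abieta-8,11,13,10(20)-tetraen-19,6-olide
Conditions: Li[HB(s-Bu)3] (2.2 equiv), THF, −78 °C to −40 °C; then aq. NH4Cl
Reagents that add atoms: none
Why: The bulky trialkylborohydride should avoid the axial trajectory at C7 (hindered by the axial H5) and add from the β face next to H6, as in equatorial attack on cyclohexanones, giving the axial 7α (7S) alcohol cis to the lactone oxygen; the lactone should survive at low temperature.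

**Step 13**
Reactants: 20 (1R,4S,5R,6R,7S)-1,7-dihydroxy-11,12,14-trimethoxy-9(10→20)-abeo-abieta-8,11,13,10(20)-tetraen-19,6-olide
Product: 21 (1R,4S,5R,6R,7S)-1,7-dihydroxy-12-methoxy-11,14-dioxo-9(10→20)-abeo-abieta-8,12,10(20)-trien-19,6-olide
Conditions: (NH4)2Ce(NO3)6, MeCN/H2O, 0 °C
Reagents that add atoms: water, O
Why: Oxidative demethylation of the para-dimethoxy pair (C11 and C14) by tetravalent cerium, through the arene radical cation and addition of water, gives the para-quinone and keeps the C12 methoxy group.

**Step 14**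
Reactants: 21 (1R,4S,5R,6R,7S)-1,7-dihydroxy-12-methoxy-11,14-dioxo-9(10→20)-abeo-abieta-8,12,10(20)-trien-19,6-olide
Product: 22 ballotiquinone
Conditions: BCl3, CH2Cl2, −78 °C; then H2O
Reagents that add atoms: none
Why: Boron chelated between the C11 carbonyl and the C12 methoxy oxygen activates the methyl group for SN2 cleavage by chloride (selective demethylation next to a carbonyl), and the hydroxyl groups are returned from their borates on work-up.

**Compound list**

1 | 1,2,4-trimethoxybenzene | COc1ccc(OC)c(OC)c1 | starting material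
2 | acetone | CC(C)=O | starting material
3 | 2-(2,3,6-trimethoxyphenyl)propan-2-ol | COc1ccc(OC)c(C(C)(C)O)c1OC | intermediate
4 | 1,2,4-trimethoxy-3-(propan-2-yl)benzene | COc1ccc(OC)c(C(C)C)c1OC | intermediate
5 | chloroacetyl chloride | ClCC(Cl)=O | starting material
6 | 2-chloro-1-[2,4,5-trimethoxy-3-(propan-2-yl)phenyl]ethan-1-one | COc1cc(C(=O)CCl)c(OC)c(C(C)C)c1OC | intermediate
7 | 1-[2-bromo-3,4,6-trimethoxy-5-(propan-2-yl)phenyl]-2-chloroethan-1-one | COc1c(Br)c(C(=O)CCl)c(OC)c(C(C)C)c1OC | intermediate
8 | (E)-3-(tert-butyldimethylsilyloxy)-N,N-dimethylbuta-1,3-dien-1-amine | CN(C)/C=C/C(=C)O[Si](C)(C)C(C)(C)C | starting material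
9 | methacrolein (2-methylprop-2-enal) | CC(=C)C=O | starting material
10 | (1S,2R)-4-(tert-butyldimethylsilyloxy)-2-(dimethylamino)-1-methylcyclohex-3-ene-1-carbaldehyde (endo cycloadduct) | O=C[C@@]1(C)CCC(O[Si](C)(C)C(C)(C)C)=C[C@H]1N(C)C | intermediate (not isolated)
11 | (1S)-1-methyl-4-oxocyclohex-2-ene-1-carbaldehyde | O=C[C@@]1(C)CCC(=O)C=C1 | intermediate
12 | formaldehyde | C=O | starting material
13 | (1S)-3-(hydroxymethyl)-1-methyl-4-oxocyclohex-2-ene-1-carbaldehyde | O=C[C@@]1(C)CCC(=O)C(CO)=C1 | intermediate
14 | tert-butyl [(3S)-3-formyl-3-methyl-6-oxocyclohex-1-en-1-yl]methyl carbonate | O=C[C@@]1(C)CCC(=O)C(COC(=O)OC(C)(C)C)=C1 | intermediate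
15 | (1S)-3-{[(tert-butoxycarbonyl)oxy]methyl}-1-methyl-4-oxocyclohex-2-ene-1-carboxylic acid | OC(=O)[C@@]1(C)CCC(=O)C(COC(=O)OC(C)(C)C)=C1 | intermediate
16 | 2-[2-bromo-3,4,6-trimethoxy-5-(propan-2-yl)phenyl]-2-oxoethyl (1S)-3-{[(tert-butoxycarbonyl)oxy]methyl}-1-methyl-4-oxocyclohex-2-ene-1-carboxylate | COc1c(Br)c(C(=O)COC(=O)[C@@]2(C)CCC(=O)C(COC(=O)OC(C)(C)C)=C2)c(OC)c(C(C)C)c1OC | intermediate
17 | (3R,3aR,7aS)-3-[2-bromo-3,4,6-trimethoxy-5-(propan-2-yl)benzoyl]-7a-methyl-4-methylidenehexahydro-2-benzofuran-1,5-dione (cis-fused γ-lactone, aroyl group trans to the ring carbon at C3a) | COc1c(Br)c(C(=O)[C@@H]2OC(=O)[C@@]3(C)CCC(=O)C(=C)[C@@H]23)c(OC)c(C(C)C)c1OC | intermediate (not isolated)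
18 | (4S,5R,6R)-11,12,14-trimethoxy-1,7-dioxo-9(10→20)-abeo-abieta-8,11,13,10(20)-tetraen-19,6-olide | CC(C)c1c(OC)c(OC)c2c(c1OC)C(=O)[C@@H]1OC(=O)[C@@]3(C)CCC(=O)C(=C2)[C@@H]13 | intermediate
19 | (1R,4S,5R,6R)-1-hydroxy-11,12,14-trimethoxy-7-oxo-9(10→20)-abeo-abieta-8,11,13,10(20)-tetraen-19,6-olide (1β-alcohol) | CC(C)c1c(OC)c(OC)c2c(c1OC)C(=O)[C@@H]1OC(=O)[C@@]3(C)CC[C@@H](O)C(=C2)[C@@H]13 | intermediate
20 | (1R,4S,5R,6R,7S)-1,7-dihydroxy-11,12,14-trimethoxy-9(10→20)-abeo-abieta-8,11,13,10(20)-tetraen-19,6-olide (1β,7α-diol) | CC(C)c1c(OC)c(OC)c2c(c1OC)[C@H](O)[C@@H]1OC(=O)[C@@]3(C)CC[C@@H](O)C(=C2)[C@@H]13 | intermediate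
21 | (1R,4S,5R,6R,7S)-1,7-dihydroxy-12-methoxy-11,14-dioxo-9(10→20)-abeo-abieta-8,12,10(20)-trien-19,6-olide (12-O-methylballotiquinone) | CC(C)C1=C(OC)C(=O)C2=C(C1=O)[C@H](O)[C@@H]1OC(=O)[C@@]3(C)CC[C@@H](O)C(=C2)[C@@H]13 | intermediate
22 | ballotiquinone, (1R,4S,5R,6R,7S)-1,7,12-trihydroxy-11,14-dioxo-9(10→20)-abeo-abieta-8,12,10(20)-trien-19,6-olide | CC(C)C1=C(O)C(=O)C2=C(C1=O)[C@H](O)[C@@H]1OC(=O)[C@@]3(C)CC[C@@H](O)C(=C2)[C@@H]13 | target

**Count.** Total steps: 14. Longest linear sequence: 10 steps (steps 5 to 14 from 8 and 9; equally steps 1 to 4 and 9 to 14 from 1).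

**Steps most likely to fail**

Step 10. The arylpalladium intermediate may insert in the 6-exo sense, may be protonated instead of undergoing β-hydride elimination, or the trans ring closure may be so slow that C6 epimerises first. The fallback sets out from 16 and comes back at 18, with the two bond formations separated. Pd(PPh3)4 in THF at 23 °C performs only the allylic alkylation, and the bicyclic lactone 17 is isolated. Bu3SnH/AIBN (slow addition, benzene, 80 °C) then forms the aryl radical at C9, which adds to the terminal carbon of the enone (7-endo radical conjugate addition) to give (4S,5R,6R,10R)-11,12,14-trimethoxy-1,7-dioxo-9(10→20)-abeo-abieta-8,11,13-trien-19,6-olide F1. DDQ in dioxane at 80 °C removes the benzylic hydride at C20 and the proton at C10 and gives 18.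

Step 6. The Lewis-base catalyst may add too slowly to the enone β-carbon next to the quaternary centre, so that hydroxymethylation stalls or the aldehyde is consumed in side reactions. The fallback sets out from 11 and comes back at 13. I2 and pyridine in CH2Cl2 give (1S)-3-iodo-1-methyl-4-oxocyclohex-2-ene-1-carbaldehyde F2 by addition–elimination α-iodination. Stille coupling of F2 with (tributylstannyl)methanol (Pd(PPh3)4, dioxane, 80 °C) gives 13.

Step 14. The Lewis acid may ionise or chlorinate the allylic C1 alcohol or the C7 alcohol before the methyl ether is cleaved. The fallback sets out from 21 and comes back at 22: the vinylogous methyl ester is cleaved by addition–elimination at C12 instead (LiOH, THF/H2O, 0 °C, short contact; then dilute HCl, which should also reclose any opened lactone). This fallback makes no new compound (F0).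

**Further compounds**

F1 | step 10 | (4S,5R,6R,10R)-11,12,14-trimethoxy-1,7-dioxo-9(10→20)-abeo-abieta-8,11,13-trien-19,6-olide (10β-H) | CC(C)c1c(OC)c(OC)c2c(c1OC)C(=O)[C@@H]1OC(=O)[C@@]3(C)CCC(=O)[C@H](C2)[C@@H]13
F2 | step 6 | (1S)-3-iodo-1-methyl-4-oxocyclohex-2-ene-1-carbaldehyde | O=C[C@@]1(C)CCC(=O)C(I)=C1
F0 | step 14 | none | none
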